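**Retrosynthetic overview**

1. Siphulin is a 5-heptyl-7-hydroxychromone (rings A and B) joined through C2–CH2 to ring C (C1'–C6'), a 2-carboxy-3,5-dihydroxyphenyl group. The route rests on ring C: C1' (CH2-bearing), C2' (CO2H), C3' (OH) and C4' (H) are C6, C5, C4 and C3 of a 4-alkoxy-2-pyrone-5-carboxylate, and C5'(OH)–C6'(H) is the two-carbon unit of a ketene acetal, with the ester para to the new oxygen.
2. Disconnections, backwards: three O–benzyl bonds (hydrogenolysis); C1'–C6' and C4'–C5' ([4+2] of the 6-(chromonylmethyl)pyrone with 1,1-bis(trimethylsilyloxy)ethene, then loss of CO2 and Me3SiOH); pyrone O1–C2 (lactonisation) and C5–C6 (C-acylation of dibenzyl 3-oxopentanedioate with the chromon-2-ylacetyl chloride).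
3. Chromon-2-ylacetic acid: CH2–CO2H bond by lateral carboxylation of the 2-methylchromone; chromone C2–C3 and O1–C2 by Claisen condensation and cyclodehydration of the acetophenone made from 5-heptylresorcinol.
4. Order of ring formation: ring A is bought; ring B (step 3); the sacrificial 2-pyrone (step 7); ring C (step 10).

Key step: step 10

Assumption: the Hoesch acylation of 5-heptylresorcinol is taken to occur at C4 (ortho to one hydroxyl, para to the other), as with orcinol and olivetol; 11 and 16 are racemic and carry the only, transient, stereocentres of the route.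

**Route**

Step 1
Reactants: 1 5-heptylbenzene-1,3-diol
Product: 3 1-(2-heptyl-4,6-dihydroxyphenyl)ethan-1-one, via ketiminium chloride 2 (not isolated)
Conditions: MeCN, ZnCl2, HCl (g), Et2O, 0 °C; then H2O, reflux
Reagents that add atoms: acetonitrile (CC#N); water (O)
Why: Hoesch acylation, in which the protonated nitrile attacks the resorcinol at the position ortho to one hydroxyl and para to the other, and hydrolysis of ketiminium salt 2 should give the aryl methyl ketone.

Step 2
Reactants: 3 1-(2-heptyl-4,6-dihydroxyphenyl)ethan-1-one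
Product: 4 1-[4-(benzyloxy)-2-heptyl-6-hydroxyphenyl]ethan-1-one
Conditions: BnBr (1.05 equiv), K2CO3, acetone, reflux
Reagents that add atoms: benzyl bromide (BrCc1ccccc1)
Why: Williamson etherification, selective because the ortho hydroxyl is held in a hydrogen bond to the ketone, so that one equivalent of benzyl bromide with a weak base should alkylate only the para hydroxyl.

Step 3
Reactants: 4 1-[4-(benzyloxy)-2-heptyl-6-hydroxyphenyl]ethan-1-one
Product: 6 7-(benzyloxy)-5-heptyl-2-methyl-4H-chromen-4-one, via diketone 5 (not isolated)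
Conditions: NaH (4 equiv), EtOAc, THF, reflux; 1 M HCl work-up; then TsOH·H2O (cat.), toluene, 90 °C
Reagents that add atoms: ethyl acetate (CCOC(C)=O)
Why: Crossed Claisen condensation of the ketone enolate with ethyl acetate gives o-hydroxyaryl 1,3-diketone 5, which under acid catalysis should close ring B by 6-exo-trig addition of the phenol to the distal carbonyl followed by dehydration.

Step 4
Reactants: 6 7-(benzyloxy)-5-heptyl-2-methyl-4H-chromen-4-one
Product: 7 [7-(benzyloxy)-5-heptyl-4-oxo-4H-chromen-2-yl]acetic acid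
Conditions: LiN(iPr)2 (2.2 equiv), THF, −78 °C; CO2 (g), −78 °C; 1 M HCl, 0 °C
Reagents that add atoms: carbon dioxide (O=C=O)
Why: Lateral (vinylogous) deprotonation of the 2-methyl group of a 4-pyranone gives the extended dienolate, which CO2 should carboxylate at the exocyclic carbon, the second equivalent of base holding the acidic product as its dianion until the cold quench.

Step 5
Reactants: 8 dimethyl 3-oxopentanedioate
Product: 9 dibenzyl 3-oxopentanedioate
Conditions: BnOH (3 equiv), DMAP (cat.), toluene, reflux, MeOH distilled off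
Reagents that add atoms: benzyl alcohol (OCc1ccccc1)
Why: Transesterification of a β-keto ester, driven to completion by removal of methanol.

Step 6
Reactants: 7 [7-(benzyloxy)-5-heptyl-4-oxo-4H-chromen-2-yl]acetic acid and 9 dibenzyl 3-oxopentanedioate
Product: 11 dibenzyl 2-{[7-(benzyloxy)-5-heptyl-4-oxo-4H-chromen-2-yl]acetyl}-3-oxopentanedioate, via acid chloride 10 (not isolated)
Conditions: 7, Me2C=C(Cl)NMe2, CH2Cl2, 0 °C; then added to 9 (1.5 equiv), MgCl2, pyridine, CH2Cl2, 0 °C to rt; 1 M HCl work-up
Reagents that add atoms: none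
Why: Magnesium-mediated C-acylation of a β-keto ester (Rathke conditions), in which the chelated enolate of 9 should react at carbon with acid chloride 10, itself made under neutral conditions with the chloroenamine so that neither HCl nor a strong amine base can attack the chromone or form the ketene; the product stays as a magnesium chelate, which blocks a second acylation.

Step 7
Reactants: 11 dibenzyl 2-{[7-(benzyloxy)-5-heptyl-4-oxo-4H-chromen-2-yl]acetyl}-3-oxopentanedioate
Product: 12 benzyl 6-{[7-(benzyloxy)-5-heptyl-4-oxo-4H-chromen-2-yl]methyl}-4-hydroxy-2-oxo-2H-pyran-5-carboxylate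
Conditions: TsOH·H2O (cat.), toluene, 100 °C
Reagents that add atoms: none
Why: Lactonisation, in which the enol oxygen of the new acyl group attacks the remote benzyl ester (6-exo-trig) with loss of benzyl alcohol to give the 4-hydroxy-2-pyrone, the usual fate of 2-acyl-3-oxoglutarates under acidic or thermal conditions, where Claisen C-cyclisation does not compete.

Step 8
Reactants: 12 benzyl 6-{[7-(benzyloxy)-5-heptyl-4-oxo-4H-chromen-2-yl]methyl}-4-hydroxy-2-oxo-2H-pyran-5-carboxylate
Product: 13 benzyl 4-(benzyloxy)-6-{[7-(benzyloxy)-5-heptyl-4-oxo-4H-chromen-2-yl]methyl}-2-oxo-2H-pyran-5-carboxylate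
Conditions: BnOH, PPh3, DIAD, THF, 0 °C to rt
Reagents that add atoms: benzyl alcohol (OCc1ccccc1)
Why: Mitsunobu etherification, in which the strongly acidic 4-hydroxyl is the pronucleophile and is alkylated on oxygen by the benzyloxyphosphonium ion, a neutral method known to give 4-alkoxy-2-pyrones and one that should leave the acidic bridging CH2 unalkylated.

Step 9
Reactants: 14 trimethylsilyl acetate
Product: 15 1,1-bis(trimethylsilyloxy)ethene
Conditions: LiN(iPr)2, THF, −78 °C; Me3SiCl, −78 °C to rt; filtration and distillation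
Reagents that add atoms: chlorotrimethylsilane (C[Si](C)(C)Cl)
Why: O-silylation of the lithium enolate of a silyl ester (Ainsworth preparation of ketene bis(silyl) acetals).

Step 10
Reactants: 13 benzyl 4-(benzyloxy)-6-{[7-(benzyloxy)-5-heptyl-4-oxo-4H-chromen-2-yl]methyl}-2-oxo-2H-pyran-5-carboxylate and 15 1,1-bis(trimethylsilyloxy)ethene
Product: 19 benzyl 2-(benzyloxy)-6-{[7-(benzyloxy)-5-heptyl-4-oxo-4H-chromen-2-yl]methyl}-4-hydroxybenzoate, via bridged lactone 16 (not isolated), via cyclohexadiene 17 (not isolated), via aryl silyl ether 18 (not isolated)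
Conditions: 15 (5 equiv), toluene, sealed tube, 130 °C; then 1 M HCl, THF, rt
Reagents that add atoms: none
Why: The pyrone C3–C6 diene, made electron-poor by the lactone carbonyl and the C5 ester, should take up the electron-rich ketene acetal in an inverse-electron-demand Diels-Alder reaction in which the CH2 of 15 bonds to C6 (β to the ester, the most electrophilic terminus) and the acetal carbon to C3, giving bridged lactone 16. Retro-[4+2] loss of CO2 from 16 gives diene 17, 1,2-elimination of trimethylsilanol across C5'–C6' aromatises it to silyl ether 18, and the acidic work-up frees the C5' phenol. The closest known reaction type is the cycloaddition of 2-pyrone-5-carboxylates (coumalates) with 1,1-dialkoxyethenes, which gives 4-alkoxybenzoates with the same para placing of ester and new oxygen. Ring C is closed by an intermolecular [4+2] cycloaddition that forms C1'–C6' and C4'–C5' in one operation; the two bridgehead centres of racemic 16 are lost on aromatisation, so no stereocenter has to be controlled. The step needs regioselectivity, which the polarisation of the diene by the C5 ester secures (the 4-benzyloxy donor keeps C3 the electron-rich terminus), and chemoselectivity for the pyrone over the chromone C2–C3 bond, which should hold because a ketene silyl acetal adds to a chromone only under Lewis-acid activation and none is present. The 4-benzyloxy group and the C6 substituent slow the diene, hence the excess of 15 and the sealed-tube temperature.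

Step 11
Reactants: 19 benzyl 2-(benzyloxy)-6-{[7-(benzyloxy)-5-heptyl-4-oxo-4H-chromen-2-yl]methyl}-4-hydroxybenzoate
Product: 20 siphulin, 2-[(5-heptyl-7-hydroxy-4-oxo-4H-chromen-2-yl)methyl]-4,6-dihydroxybenzoic acid
Conditions: H2 (1 atm), 10% Pd/C, EtOAc–MeOH, rt
Reagents that add atoms: none
Why: Catalytic hydrogenolysis should cleave the two benzyl ethers and the benzyl ester together, while the chromone C2–C3 bond, part of a vinylogous ester, is reduced much more slowly at 1 atm and rt.

**Compound list**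

1 | 5-heptylbenzene-1,3-diol | CCCCCCCc1cc(O)cc(O)c1 | starting material
2 | 1-(2-heptyl-4,6-dihydroxyphenyl)ethan-1-iminium chloride | CCCCCCCc1cc(O)cc(O)c1C(C)=[NH2+].[Cl-] | intermediate
3 | 1-(2-heptyl-4,6-dihydroxyphenyl)ethan-1-one | CCCCCCCc1cc(O)cc(O)c1C(C)=O | intermediate
4 | 1-[4-(benzyloxy)-2-heptyl-6-hydroxyphenyl]ethan-1-one | CCCCCCCc1cc(OCc2ccccc2)cc(O)c1C(C)=O | intermediate
5 | 1-[4-(benzyloxy)-2-heptyl-6-hydroxyphenyl]butane-1,3-dione | CCCCCCCc1cc(OCc2ccccc2)cc(O)c1C(=O)CC(C)=O | intermediate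
6 | 7-(benzyloxy)-5-heptyl-2-methyl-4H-chromen-4-one | CCCCCCCc1cc(OCc2ccccc2)cc2oc(C)cc(=O)c12 | intermediate
7 | [7-(benzyloxy)-5-heptyl-4-oxo-4H-chromen-2-yl]acetic acid | CCCCCCCc1cc(OCc2ccccc2)cc2oc(CC(=O)O)cc(=O)c12 | intermediate
8 | dimethyl 3-oxopentanedioate | COC(=O)CC(=O)CC(=O)OC | starting material
9 | dibenzyl 3-oxopentanedioate | O=C(CC(=O)OCc1ccccc1)CC(=O)OCc1ccccc1 | intermediate
10 | [7-(benzyloxy)-5-heptyl-4-oxo-4H-chromen-2-yl]acetyl chloride | CCCCCCCc1cc(OCc2ccccc2)cc2oc(CC(=O)Cl)cc(=O)c12 | intermediate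
11 | dibenzyl 2-{[7-(benzyloxy)-5-heptyl-4-oxo-4H-chromen-2-yl]acetyl}-3-oxopentanedioate (triketo tautomer drawn; racemic, enolised at C2) | CCCCCCCc1cc(OCc2ccccc2)cc2oc(CC(=O)C(C(=O)OCc3ccccc3)C(=O)CC(=O)OCc3ccccc3)cc(=O)c12 | intermediate
12 | benzyl 6-{[7-(benzyloxy)-5-heptyl-4-oxo-4H-chromen-2-yl]methyl}-4-hydroxy-2-oxo-2H-pyran-5-carboxylate | O=c1cc(O)c(C(=O)OCc2ccccc2)c(Cc2cc(=O)c3c(CCCCCCC)cc(OCc4ccccc4)cc3o2)o1 | intermediate
13 | benzyl 4-(benzyloxy)-6-{[7-(benzyloxy)-5-heptyl-4-oxo-4H-chromen-2-yl]methyl}-2-oxo-2H-pyran-5-carboxylate | O=c1cc(OCc2ccccc2)c(C(=O)OCc2ccccc2)c(Cc2cc(=O)c3c(CCCCCCC)cc(OCc4ccccc4)cc3o2)o1 | intermediate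
14 | trimethylsilyl acetate | CC(=O)O[Si](C)(C)C | starting material
15 | 1,1-bis(trimethylsilyloxy)ethene | C=C(O[Si](C)(C)C)O[Si](C)(C)C | intermediate
16 | benzyl 5-(benzyloxy)-1-{[7-(benzyloxy)-5-heptyl-4-oxo-4H-chromen-2-yl]methyl}-3-oxo-8,8-bis(trimethylsilyloxy)-2-oxabicyclo[2.2.2]oct-5-ene-6-carboxylate (racemic; bridgehead configuration fixed by the bicycle) | O=C1OC2(Cc3cc(=O)c4c(CCCCCCC)cc(OCc5ccccc5)cc4o3)CC(O[Si](C)(C)C)(O[Si](C)(C)C)C1C(OCc1ccccc1)=C2C(=O)OCc1ccccc1 | intermediate
17 | benzyl 6-(benzyloxy)-2-{[7-(benzyloxy)-5-heptyl-4-oxo-4H-chromen-2-yl]methyl}-4,4-bis(trimethylsilyloxy)cyclohexa-1,5-diene-1-carboxylate | C1(Cc3cc(=O)c4c(CCCCCCC)cc(OCc5ccccc5)cc4o3)=C(C(=O)OCc2ccccc2)C(OCc2ccccc2)=CC(O[Si](C)(C)C)(O[Si](C)(C)C)C1 | intermediate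
18 | benzyl 2-(benzyloxy)-6-{[7-(benzyloxy)-5-heptyl-4-oxo-4H-chromen-2-yl]methyl}-4-(trimethylsilyloxy)benzoate | CCCCCCCc1cc(OCc3ccccc3)cc2oc(Cc3cc(O[Si](C)(C)C)cc(OCc4ccccc4)c3C(=O)OCc3ccccc3)cc(=O)c12 | intermediate
19 | benzyl 2-(benzyloxy)-6-{[7-(benzyloxy)-5-heptyl-4-oxo-4H-chromen-2-yl]methyl}-4-hydroxybenzoate | CCCCCCCc1cc(OCc3ccccc3)cc2oc(Cc3cc(O)cc(OCc4ccccc4)c3C(=O)OCc3ccccc3)cc(=O)c12 | intermediate
20 | siphulin, 2-[(5-heptyl-7-hydroxy-4-oxo-4H-chromen-2-yl)methyl]-4,6-dihydroxybenzoic acid | CCCCCCCc1cc(O)cc2oc(Cc3cc(O)cc(O)c3C(=O)O)cc(=O)c12 | target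

**Step count and risks**

Total step count: 11. Longest linear sequence: 9 steps (steps 1, 2, 3, 4, 6, 7, 8, 10 and 11).

Steps most likely to fail:

1. Step 10. The cycloaddition may stall because the 4-benzyloxy donor and the C6 substituent deactivate the diene. The ketene acetal may also transfer a silyl group to the acidic bridging CH2, giving an unreactive silyl dienol ether, and may decompose on long heating. Fallback, setting out from 4 and coming back at 20: ring C is bought as an arene and its carboxyl group is put on last.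
   - Crossed Claisen condensation of 4 with methyl 3,5-dimethoxyphenylacetate (NaH, THF, reflux) should give 1-[4-(benzyloxy)-2-heptyl-6-hydroxyphenyl]-4-(3,5-dimethoxyphenyl)butane-1,3-dione F1.
   - Cyclodehydration (TsOH·H2O, toluene, 90 °C) should give 7-(benzyloxy)-2-[(3,5-dimethoxyphenyl)methyl]-5-heptyl-4H-chromen-4-one F2.
   - BBr3 (CH2Cl2, −78 to 0 °C) should cleave the three ethers to 2-[(3,5-dihydroxyphenyl)methyl]-5-heptyl-7-hydroxy-4H-chromen-4-one F3.
   - Ortho-carboxylation of the resorcinol ring with MeOMgOCO2Me (DMF, 120 °C), the Kolbe–Schmitt-type reaction that turns 5-alkylresorcinols into 6-alkyl-2,4-dihydroxybenzoic acids, should give 20. The ring-A phenoxide, a vinylogous carboxylate, is the poorer carbon nucleophile, and the two free ortho positions next to the CH2 on ring C are equivalent.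

2. Step 6. Acid chloride 10 may lose HCl to the ketene and self-condense, and the enolate may be acylated twice or on oxygen. Fallback, setting out from 7 and coming back at 11: the two acyl units are joined in the opposite order without an acid chloride of 7.
   - 1,1'-Carbonyldiimidazole (THF, rt) should give the acyl imidazole 2-[7-(benzyloxy)-5-heptyl-4-oxo-4H-chromen-2-yl]-1-(1H-imidazol-1-yl)ethan-1-one F4.
   - Mg(O2CCH2CO2Bn)2 (THF, rt; Masamune–Brooks decarboxylative acylation) should give benzyl 4-[7-(benzyloxy)-5-heptyl-4-oxo-4H-chromen-2-yl]-3-oxobutanoate F5.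
   - The magnesium chelate of F5 (MgCl2, pyridine, CH2Cl2, 0 °C) is acylated at C2 with benzyl 3-chloro-3-oxopropanoate to give 11.

3. Step 4. Lateral deprotonation may be incomplete, the base may open the pyranone ring or metalate C3, and the vinylogous β-keto acid may decarboxylate during work-up. Fallback, setting out from 4 and coming back at 7: the carboxyl group is introduced before ring B is closed.
   - Step 3 is stopped after the Claisen condensation and diketone 5 is isolated.
   - Its trianion (LiN(iPr)2, 3.3 equiv, THF, 0 °C) is carboxylated with CO2 at the terminal methyl carbanion (polyanion carboxylation of a β-diketone) to give 5-[4-(benzyloxy)-2-heptyl-6-hydroxyphenyl]-3,5-dioxopentanoic acid F6.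
   - Cyclodehydration at rt (TsOH·H2O, CH2Cl2) should give 7.

**Further compounds**

F1 | step 10 | 1-[4-(benzyloxy)-2-heptyl-6-hydroxyphenyl]-4-(3,5-dimethoxyphenyl)butane-1,3-dione | CCCCCCCc1cc(OCc2ccccc2)cc(O)c1C(=O)CC(=O)Cc1cc(OC)cc(OC)c1
F2 | step 10 | 7-(benzyloxy)-2-[(3,5-dimethoxyphenyl)methyl]-5-heptyl-4H-chromen-4-one | CCCCCCCc1cc(OCc2ccccc2)cc2oc(Cc3cc(OC)cc(OC)c3)cc(=O)c12
F3 | step 10 | 2-[(3,5-dihydroxyphenyl)methyl]-5-heptyl-7-hydroxy-4H-chromen-4-one | CCCCCCCc1cc(O)cc2oc(Cc3cc(O)cc(O)c3)cc(=O)c12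
F4 | step 6 | 2-[7-(benzyloxy)-5-heptyl-4-oxo-4H-chromen-2-yl]-1-(1H-imidazol-1-yl)ethan-1-one | CCCCCCCc1cc(OCc2ccccc2)cc2oc(CC(=O)n3ccnc3)cc(=O)c12
F5 | step 6 | benzyl 4-[7-(benzyloxy)-5-heptyl-4-oxo-4H-chromen-2-yl]-3-oxobutanoate | CCCCCCCc1cc(OCc2ccccc2)cc2oc(CC(=O)CC(=O)OCc3ccccc3)cc(=O)c12
F6 | step 4 | 5-[4-(benzyloxy)-2-heptyl-6-hydroxyphenyl]-3,5-dioxopentanoic acid | CCCCCCCc1cc(OCc2ccccc2)cc(O)c1C(=O)CC(=O)CC(=O)O
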